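**Plan**
- Retrosynthesis: the CH2–CH2 bond of the butynyl chain (propargylic carbon to O-bearing carbon) is cut first, giving a propargylic bromide and an (acyloxymethyl)zinc reagent. Next the C(sp)–C5' bond to the second thiophene is cut, then the senecioate C–O bond. The zinc fragment goes back through O–CH2–I to 3-methylbutanoyl chloride and formaldehyde.
- Forward: no ring is built; the 2,2'-bithiophene is bought intact in 1. CHO is reduced to CH2OH and esterified, propargyl alcohol is coupled onto C5', and OH is exchanged for Br. Separately the acyl chloride is taken to the chloromethyl and then the iodomethyl ester. The two halves are joined last, with both esters in place and no protecting group.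
- Enabling feature: the propargylic CH2 next to the C≡C on C5' of the thiophene ring has a weak C–Br bond and gives a delocalised propargyl radical whose unsubstituted CH2 end is the accessible one. The O–CH2 carbon carries an ester whose C=O can chelate zinc, so the α-oxygenated organozinc should neither eliminate nor attack esters.
- Stereochemistry: none to set. There is no stereocentre, and the only C=C carries two methyl groups on one carbon.

Key step: step 7

Assumption: paraformaldehyde is entered as its monomer formaldehyde (9), and 5'-bromo-[2,2'-bithiophene]-5-carbaldehyde (1) is taken as a purchasable starting material.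

**Route**

Step 1
Reactants: 1 5'-bromo-[2,2'-bithiophene]-5-carbaldehyde
Product: 2 (5'-bromo-[2,2'-bithiophen]-5-yl)methanol
Conditions: NaBH4, MeOH/THF, 0 °C
Reagents that add atoms: none
Why: Borohydride reduction of the aryl aldehyde should give the primary alcohol chemoselectively, leaving the C–Br bond and both thiophene rings untouched.

Step 2
Reactants: 2 (5'-bromo-[2,2'-bithiophen]-5-yl)methanol; 3 3-methylbut-2-enoic acid
Product: 4 (5'-bromo-[2,2'-bithiophen]-5-yl)methyl 3-methylbut-2-enoate
Conditions: DCC, DMAP (cat.), CH2Cl2, 0 °C to rt
Reagents that add atoms: none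
Why: Steglich esterification should acylate the primary thienylmethyl alcohol under near-neutral conditions, avoiding acid ionisation of the thienylmethyl position and limiting base-induced migration of the C=C out of conjugation.

Step 3
Reactants: 4 (5'-bromo-[2,2'-bithiophen]-5-yl)methyl 3-methylbut-2-enoate; 5 prop-2-yn-1-ol
Product: 6 [5'-(3-hydroxyprop-1-yn-1-yl)-[2,2'-bithiophen]-5-yl]methyl 3-methylbut-2-enoate
Conditions: PdCl2(PPh3)2 (cat.), CuI (cat.), Et3N, THF (degassed), 50 °C
Reagents that add atoms: none
Why: Sonogashira coupling at the 2-bromothiophene C5'–Br bond with the terminal alkyne should form the C(sp2)–C(sp) bond, and the free hydroxyl and the ester are tolerated.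

Step 4
Reactants: 6 [5'-(3-hydroxyprop-1-yn-1-yl)-[2,2'-bithiophen]-5-yl]methyl 3-methylbut-2-enoate
Product: 7 [5'-(3-bromoprop-1-yn-1-yl)-[2,2'-bithiophen]-5-yl]methyl 3-methylbut-2-enoate
Conditions: CBr4, PPh3 (added last), CH2Cl2, 0 °C; used promptly
Reagents that add atoms: carbon tetrabromide, BrC(Br)(Br)Br
Why: The Appel reaction should convert the primary propargylic alcohol into the bromide through an alkoxyphosphonium ion and SN2 attack of bromide, under neutral conditions that the ester survives.

Step 5
Reactants: 8 3-methylbutanoyl chloride; 9 formaldehyde (as paraformaldehyde)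
Product: 10 chloromethyl 3-methylbutanoate
Conditions: ZnCl2 (cat.), neat, 70 °C; distillation
Reagents that add atoms: none
Why: Lewis-acid-catalysed addition of the acyl chloride across the C=O of formaldehyde is the standard entry to chloromethyl esters and should give the α-chloroalkyl ester.

Step 6
Reactants: 10 chloromethyl 3-methylbutanoate
Product: 11 iodomethyl 3-methylbutanoate
Conditions: NaI, acetone, rt, dark
Reagents that add atoms: sodium iodide, [Na+].[I-]
Why: Finkelstein exchange (SN2 at the activated O–CH2–Cl carbon, driven by precipitation of NaCl) should give the iodide needed for zinc insertion.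

Step 7
Reactants: 7 [5'-(3-bromoprop-1-yn-1-yl)-[2,2'-bithiophen]-5-yl]methyl 3-methylbut-2-enoate; 11 iodomethyl 3-methylbutanoate
Product: 13 [5'-[4-[(3-methylbutanoyl)oxy]but-1-yn-1-yl]-[2,2'-bithiophen]-5-yl]methyl 3-methylbut-2-enoate, via [(3-methylbutanoyl)oxy]methylzinc iodide 12 (not isolated)
Conditions: 11, Zn dust (activated with BrCH2CH2Br, TMSCl), THF, 10–15 °C; then 7, NiCl2·glyme (10 mol%), 2,2':6',2''-terpyridine (10 mol%), DMA/THF, rt
Reagents that add atoms: zinc dust, [Zn] (zinc is held only in intermediate 12 and is not in 13)
Why: Proposed new method: zinc inserts into the C–I bond of 11 to give the α-acyloxymethylzinc iodide 12, which transmetalates to a terpyridine-ligated Ni(I) centre; the Ni(I)–CH2OC(O)R species abstracts bromine from the propargylic C–Br bond of 7, the propargyl radical is captured by nickel, and reductive elimination from Ni(III) forms the CH2–CH2 bond and returns Ni(I). The closest known reaction types are the nickel/terpyridine-catalysed Negishi coupling of propargylic bromides with alkylzinc halides, which gives propargylic products, and the copper-mediated coupling of (acyloxymethyl)zinc iodides with allylic halides; what is new is an α-acyloxymethylzinc nucleophile in the nickel-catalysed propargylic coupling. No ring is closed and no stereocentre is formed. The step needs bond formation at the propargylic CH2 and not at the thiophene-bearing alkyne carbon (allene formation), which the unsubstituted primary terminus and the retained conjugation of the C≡C bond with the thiophene ring should secure. It also needs selectivity for the C–Br bond over the thienylmethyl C–O bond and the two ester carbonyls, which the low basicity of the chelated organozinc and the room-temperature radical activation of the weak propargylic C–Br bond should secure.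

**Compound list**
1 | 5'-bromo-[2,2'-bithiophene]-5-carbaldehyde | O=Cc1ccc(-c2ccc(Br)s2)s1 | starting material
2 | (5'-bromo-[2,2'-bithiophen]-5-yl)methanol | OCc1ccc(-c2ccc(Br)s2)s1 | intermediate
3 | 3-methylbut-2-enoic acid | CC(C)=CC(=O)O | starting material
4 | (5'-bromo-[2,2'-bithiophen]-5-yl)methyl 3-methylbut-2-enoate | CC(C)=CC(=O)OCc1ccc(-c2ccc(Br)s2)s1 | intermediate
5 | prop-2-yn-1-ol | C#CCO | starting material
6 | [5'-(3-hydroxyprop-1-yn-1-yl)-[2,2'-bithiophen]-5-yl]methyl 3-methylbut-2-enoate | CC(C)=CC(=O)OCc1ccc(-c2ccc(C#CCO)s2)s1 | intermediate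
7 | [5'-(3-bromoprop-1-yn-1-yl)-[2,2'-bithiophen]-5-yl]methyl 3-methylbut-2-enoate | CC(C)=CC(=O)OCc1ccc(-c2ccc(C#CCBr)s2)s1 | intermediate
8 | 3-methylbutanoyl chloride | CC(C)CC(=O)Cl | starting material
9 | formaldehyde (used as paraformaldehyde) | C=O | starting material
10 | chloromethyl 3-methylbutanoate | CC(C)CC(=O)OCCl | intermediate
11 | iodomethyl 3-methylbutanoate | CC(C)CC(=O)OCI | intermediate
12 | [(3-methylbutanoyl)oxy]methylzinc iodide (not isolated) | CC(C)CC(=O)OC[Zn]I | intermediate
13 | [5'-[4-[(3-methylbutanoyl)oxy]but-1-yn-1-yl]-[2,2'-bithiophen]-5-yl]methyl 3-methylbut-2-enoate | CC(C)=CC(=O)OCc1ccc(-c2ccc(C#CCCOC(=O)CC(C)C)s2)s1 | target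

**Summary**
Total step count: 7. Longest linear sequence: 5 steps (steps 1, 2, 3, 4, 7); the side branch (steps 5, 6) joins at step 7.

**Steps most likely to fail**

1. Step 7 (Proposed new method). The chelated α-acyloxymethylzinc may fail to transmetalate to nickel, the propargylic bromide may undergo reductive homocoupling, or C–C bond formation may occur at the thiophene-bearing alkyne carbon. Fallback with known chemistry, setting out from 4 and returning at 13: purchased but-3-yn-1-ol F1 is acylated with 8 (pyridine, CH2Cl2, 0 °C) to but-3-yn-1-yl 3-methylbutanoate F2. F2 is then joined to bromide 4 by Sonogashira coupling (PdCl2(PPh3)2, CuI, Et3N, THF, 50 °C), which should give 13 directly. The thiophene–alkyne bond is then formed last, with the four-carbon chain and its ester already complete.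

2. Step 4. The electron-rich (bithienyl)propargylic bromide may decompose during formation or isolation, by ionisation, propargyl-to-allenyl bromide isomerisation, oligomerisation, or quaternisation of PPh3. Fallback, setting out from 6 and returning at 13: 6 is converted with N-chlorosuccinimide/PPh3 (THF, 0 °C) into the more robust chloride [5'-(3-chloroprop-1-yn-1-yl)-[2,2'-bithiophen]-5-yl]methyl 3-methylbut-2-enoate F3. F3 replaces 7 as the electrophile in the nickel-catalysed coupling with 12, so the labile bromide is never isolated. This fallback still relies on the step 7 coupling.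

3. Step 3. Oxidative addition into the electron-rich C5'–Br bond may be slow, letting oxidative dimerisation of propargyl alcohol and palladium insertion into the thienylmethyl C–O bond compete. Fallback, setting out from 1 and returning at 6: the coupling is run first on the aldehyde-activated bromide 1 with purchased tert-butyldimethyl(prop-2-yn-1-yloxy)silane F4 (same Pd/Cu conditions), giving 5'-[3-(tert-butyldimethylsilyloxy)prop-1-yn-1-yl]-[2,2'-bithiophene]-5-carbaldehyde F5. NaBH4 reduction gives [5'-[3-(tert-butyldimethylsilyloxy)prop-1-yn-1-yl]-[2,2'-bithiophen]-5-yl]methanol F6. Steglich esterification with 3 gives [5'-[3-(tert-butyldimethylsilyloxy)prop-1-yn-1-yl]-[2,2'-bithiophen]-5-yl]methyl 3-methylbut-2-enoate F7. Desilylation with HF·pyridine (THF, 0 °C) should then give 6.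

**Further compounds**
F1 | step 7 | but-3-yn-1-ol (purchased) | C#CCCO
F2 | step 7 | but-3-yn-1-yl 3-methylbutanoate | C#CCCOC(=O)CC(C)C
F3 | step 4 | [5'-(3-chloroprop-1-yn-1-yl)-[2,2'-bithiophen]-5-yl]methyl 3-methylbut-2-enoate | CC(C)=CC(=O)OCc1ccc(-c2ccc(C#CCCl)s2)s1
F4 | step 3 | tert-butyldimethyl(prop-2-yn-1-yloxy)silane (purchased) | C#CCO[Si](C)(C)C(C)(C)C
F5 | step 3 | 5'-[3-(tert-butyldimethylsilyloxy)prop-1-yn-1-yl]-[2,2'-bithiophene]-5-carbaldehyde | O=Cc1ccc(-c2ccc(C#CCO[Si](C)(C)C(C)(C)C)s2)s1
F6 | step 3 | [5'-[3-(tert-butyldimethylsilyloxy)prop-1-yn-1-yl]-[2,2'-bithiophen]-5-yl]methanol | OCc1ccc(-c2ccc(C#CCO[Si](C)(C)C(C)(C)C)s2)s1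
F7 | step 3 | [5'-[3-(tert-butyldimethylsilyloxy)prop-1-yn-1-yl]-[2,2'-bithiophen]-5-yl]methyl 3-methylbut-2-enoate | CC(C)=CC(=O)OCc1ccc(-c2ccc(C#CCO[Si](C)(C)C(C)(C)C)s2)s1
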